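## Retrosynthetic overview

1. Feature: ring A (C4a–C8a of the chromanone) is hexasubstituted. Three oxygens of different fate (C5–OH, C7–OH, C8a–O1) alternate with C6–Me, the C4a acyl carbon and C8, and C8 carries the stereocentre C1' (H, i-Pr, ring D) between two ortho oxygens. C1' is therefore set first on an open chain and ring A is built around it.
2. Last disconnection: the C2–Ph bond, by asymmetric conjugate arylation of a chromone (ring C closed from a C4a acetyl group and the C8a phenol), then debenzylation.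
3. Ring D (D1 = carbon on C1', D2 C=O, D3 C–Me, D4 C–OMe, D5 CMe2, D6 C–OH) comes from a CH2–CHO arm on C1': dianion aldol, a methoxy lactone that fixes the D4 methyl ether and the D3=D4 geometry, then Claisen-type closure of D1–D2.
4. Key disconnection: ring A by photo-Wolff/vinylketene benzannulation of diazo ketone 21 with the enantiopure siloxyalkyne 12 (bonds C7–C8, C4a–C8a, C6–C7). C1' comes from an Evans allylation, and the arm on C1' is carried as an allyl group.
5. Ring order: A (step 11), D (step 20), C (step 22). Stereocentres: C1' in step 2, C2 in step 23.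

Key step: step 11

Assumption: in step 23 the (R)-configured pyridine-oxazoline ligand is taken to deliver the 2S flavanone, by analogy with the facial sense known for cyclic enones; if a model chromone shows the opposite sense, the (S)-ligand is used.

Abbreviations: ArA = 3-acetyl-4,6-bis(benzyloxy)-5-methyl-2-[(triisopropylsilyl)oxy]phenyl (ring A after step 14, bonded through C8). RD = 2-hydroxy-4-methoxy-3,3,5-trimethyl-6-oxocyclohexa-1,4-dien-1-yl (ring D, bonded through D1).

## Route

### Siloxyalkyne 12 (steps 1–5)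

Step 1
Reactants: 1 (4R)-4-benzyl-1,3-oxazolidin-2-one; 2 3-methylbutanoyl chloride
Product: 3 (4R)-4-benzyl-3-(3-methylbutanoyl)-1,3-oxazolidin-2-one
Conditions: n-BuLi, THF, −78 °C; then 2, −78 → 0 °C
Reagents that add atoms: none
Why: N-acylation of the lithiated oxazolidinone with an acid chloride is the standard entry to Evans imides and touches no stereocentre.

Step 2
Reactants: 3 (4R)-4-benzyl-3-(3-methylbutanoyl)-1,3-oxazolidin-2-one; 4 allyl bromide
Product: 6 (4R)-4-benzyl-3-[(2R)-2-(propan-2-yl)pent-4-enoyl]-1,3-oxazolidin-2-one, via sodium Z-enolate 5 (not isolated)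
Conditions: NaN(SiMe3)2, THF, −78 °C; then 4, −78 → −40 °C
Reagents that add atoms: none
Why: Evans asymmetric alkylation, in which the chelated Z-enolate is attacked by allyl bromide on the face away from the benzyl group of the (4R)-auxiliary, should set the (2R) centre (the future C1'); the allyl group is a latent CH2–CHO arm that, unlike an ester, is inert to the ynolate and aryllithium chemistry ahead.

Step 3
Reactants: 6 (4R)-4-benzyl-3-[(2R)-2-(propan-2-yl)pent-4-enoyl]-1,3-oxazolidin-2-one
Product: 8 (2R)-2-(propan-2-yl)pent-4-enoic acid, via peroxy acid 7 (not isolated)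
Conditions: LiOH, H2O2, THF/H2O, 0 °C; then Na2SO3; then 1 M HCl
Reagents that add atoms: hydrogen peroxide, OO
Why: Hydroperoxide attacks the exocyclic carbonyl selectively even in hindered imides (auxiliary hydrolysis) and sulfite reduces the peracid to the acid, so the α-centre should not epimerise and the auxiliary is recovered.

Step 4
Reactants: 8 (2R)-2-(propan-2-yl)pent-4-enoic acid
Product: 9 ethyl (2R)-2-(propan-2-yl)pent-4-enoate
Conditions: EtI, K2CO3, DMF, rt
Reagents that add atoms: iodoethane, CCI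
Why: O-alkylation of the carboxylate (SN2 esterification) leaves the α-centre untouched because carbonate cannot deprotonate the ester.

Step 5
Reactants: 9 ethyl (2R)-2-(propan-2-yl)pent-4-enoate
Product: 12 siloxyalkyne tri(propan-2-yl){[(3R)-3-(propan-2-yl)hex-5-en-1-yn-1-yl]oxy}silane, via dibromo enolate 10 (not isolated), via lithium ynolate 11 (not isolated)
Conditions: CH2Br2, lithium 2,2,6,6-tetramethylpiperidide (from the amine and n-BuLi), THF, −78 °C; then 9; then LiN(SiMe3)2, n-BuLi, −78 °C → rt; then i-Pr3SiOTf, −78 → 0 °C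
Reagents that add atoms: dibromomethane, BrCBr; triisopropylsilyl trifluoromethanesulfonate, CC(C)[Si](OS(=O)(=O)C(F)(F)F)(C(C)C)C(C)C
Why: Kowalski ester homologation, in which LiCHBr2 adds to the ester, the dibromo enolate undergoes bromine–lithium exchange and 1,2-shift of the alkyl group with retention at the migrating carbon, gives the ynolate, which the bulky silyl triflate should trap on oxygen.

### Diazo ketone 21 (steps 6–10)

Step 6
Reactants: 13 ethyl 2-(benzyloxy)acetate; 14 acetaldehyde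
Product: 15 ethyl 2-(benzyloxy)-3-hydroxybutanoate
Conditions: LiN(i-Pr)2, THF, −78 °C; then 14; NH4Cl
Reagents that add atoms: none
Why: Aldol addition of the ester lithium enolate to acetaldehyde; the diastereomer mixture is irrelevant because both centres become sp2 in step 7.

Step 7
Reactants: 15 ethyl 2-(benzyloxy)-3-hydroxybutanoate
Product: 17 ethyl (2Z)-2-(benzyloxy)but-2-enoate, via mesylate 16 (not isolated)
Conditions: MsCl, Et3N, CH2Cl2, 0 °C; then DBU, rt
Reagents that add atoms: none
Why: Mesylation and E1cB elimination should give mainly the Z enol ether, with the methyl group trans to the ester, which is the more stable isomer of 2-alkoxy-2-enoates.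

Step 8
Reactants: 17 ethyl (2Z)-2-(benzyloxy)but-2-enoate
Product: 18 (2Z)-2-(benzyloxy)-N-methoxy-N-methylbut-2-enamide
Conditions: MeNHOMe·HCl, i-PrMgCl, THF, −20 → 0 °C
Reagents that add atoms: N,O-dimethylhydroxylamine hydrochloride, CNOC.Cl
Why: Direct amidation of the ester with the magnesium amide (Weinreb amide formation) occurs at the carbonyl, since the β-methyl, α-alkoxy enoate is a poor Michael acceptor.

Step 9
Reactants: 18 (2Z)-2-(benzyloxy)-N-methoxy-N-methylbut-2-enamide
Product: 19 (3Z)-3-(benzyloxy)pent-3-en-2-one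
Conditions: MeMgBr, THF, −20 → 0 °C; cold aq. HCl
Reagents that add atoms: methylmagnesium bromide, C[Mg]Br
Why: Grignard addition to a Weinreb amide stops at the chelated tetrahedral intermediate, so the methyl ketone should form without over-addition.

Step 10
Reactants: 19 (3Z)-3-(benzyloxy)pent-3-en-2-one
Product: 21 diazo ketone (3Z)-3-(benzyloxy)-1-diazopent-3-en-2-one, via trifluoroacetyl diketone 20 (not isolated)
Conditions: LiN(SiMe3)2, THF, −78 °C; CF3CO2CH2CF3; then MsN3, Et3N, H2O, MeCN, rt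
Reagents that add atoms: methanesulfonyl azide, CS(=O)(=O)N=[N+]=[N-]
Why: Detrifluoroacetylative diazo transfer (kinetic α'-enolate, trifluoroacetylation, Regitz-type transfer with loss of the activating group) is the reliable route to α'-diazo enones and avoids the pyrazoline formation that diazomethane gives with enoyl chlorides.

### Ring A (step 11)

Step 11
Reactants: 21 diazo ketone (3Z)-3-(benzyloxy)-1-diazopent-3-en-2-one; 12 siloxyalkyne tri(propan-2-yl){[(3R)-3-(propan-2-yl)hex-5-en-1-yn-1-yl]oxy}silane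
Product: 26 5-(benzyloxy)-6-methyl-2-[(3R)-2-methylhex-5-en-3-yl]-3-[(triisopropylsilyl)oxy]phenol, via vinylketene 22 (not isolated), via vinylcyclobutenone 23 (not isolated), via dienylketene 24 (not isolated), via cyclohexadienone 25 (not isolated)
Conditions: 21 (1.3 equiv), hν (medium-pressure Hg lamp, Pyrex), CH2Cl2, rt; then toluene, 80 °C
Reagents that add atoms: none
Why: Light expels N2 from 21 and the alkenyl group migrates (photochemical Wolff rearrangement) to give vinylketene 22, whose ketene carbon (future C7) is attacked by the nucleophilic β-carbon of the siloxyalkyne (the carbon bearing C1', future C8) while its α-carbon (C4a) bonds to the siloxy carbon (C8a), giving vinylcyclobutenone 23 by regioselective [2+2] cycloaddition. 4π-Electrocyclic opening of 23 gives dienylketene 24, ring A is closed by a disrotatory 6π-electrocyclisation that forms C6–C7, and dienone 25 tautomerises to phenol 26. The closest known reaction type is the Danheiser benzannulation in its diazo ketone variant with triisopropylsiloxyalkynes. No stereocentre is formed, and C1', which sits next to the alkyne but carries no acidic or ionisable function, should survive the neutral photochemical and thermal conditions. The selectivity needed is the regiochemistry of the [2+2] step, which the polarisation of the ynol silyl ether secures and which places C1' between the free C7 hydroxyl and the C8a silyl ether, while the Z enol ether keeps the methyl group pointing outward in the electrocyclisation. The three oxygens thus arrive in three different states (C7 free, C5 benzyl, C8a silyl), so that the one para to the methyl group can later be released alone.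

### C4a acetyl group and CH2–CHO arm (steps 12–15)

Step 12
Reactants: 26 5-(benzyloxy)-6-methyl-2-[(3R)-2-methylhex-5-en-3-yl]-3-[(triisopropylsilyl)oxy]phenol
Product: 27 {3,5-bis(benzyloxy)-4-methyl-2-[(3R)-2-methylhex-5-en-3-yl]phenoxy}triisopropylsilane
Conditions: NaH, BnBr, Bu4NI (cat.), THF, 0 °C → rt
Reagents that add atoms: benzyl bromide, BrCc1ccccc1
Why: Williamson etherification of the hindered C7 phenoxide fixes the C7/C8a differentiation, because the silyl group has no path to the meta oxygen and no nucleophile for silicon is present.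

Step 13
Reactants: 27 {3,5-bis(benzyloxy)-4-methyl-2-[(3R)-2-methylhex-5-en-3-yl]phenoxy}triisopropylsilane
Product: 28 {3,5-bis(benzyloxy)-2-bromo-4-methyl-6-[(3R)-2-methylhex-5-en-3-yl]phenoxy}triisopropylsilane
Conditions: N-bromosuccinimide, CH2Cl2, −40 → 0 °C, dark
Reagents that add atoms: N-bromosuccinimide, O=C1CCC(=O)N1Br
Why: Electrophilic aromatic bromination should occur at C4a, the only unsubstituted carbon of a 1,3,5-trioxygenated ring, much faster than at the terminal alkene or the benzyl rings.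

Step 14
Reactants: 28 {3,5-bis(benzyloxy)-2-bromo-4-methyl-6-[(3R)-2-methylhex-5-en-3-yl]phenoxy}triisopropylsilane
Product: 30 1-{2,4-bis(benzyloxy)-3-methyl-5-[(3R)-2-methylhex-5-en-3-yl]-6-[(triisopropylsilyl)oxy]phenyl}ethan-1-one, via aryllithium 29 (not isolated)
Conditions: n-BuLi, THF, −78 °C; then MeC(O)N(OMe)Me, −78 → −30 °C; NH4Cl
Reagents that add atoms: N-methoxy-N-methylacetamide, CC(=O)N(C)OC
Why: Bromine–lithium exchange and acylation of the aryllithium with a Weinreb amide (stable chelate, no over-addition) installs the C4a acetyl group; at −78 °C the triisopropylsilyl group migrates from oxygen to the ortho carbanion far more slowly than smaller silyl groups, and the allyl arm is inert.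

Step 15
Reactants: 30 1-{2,4-bis(benzyloxy)-3-methyl-5-[(3R)-2-methylhex-5-en-3-yl]-6-[(triisopropylsilyl)oxy]phenyl}ethan-1-one
Product: 32 (3R)-3-(ArA)-4-methylpentanal, via diol 31 (not isolated)
Conditions: OsO4 (2 mol%), NaIO4, 2,6-lutidine, dioxane/H2O, rt
Reagents that add atoms: osmium tetroxide, O=[Os](=O)(=O)=O (catalytic oxygen carrier); sodium periodate, [Na+].[O-]I(=O)(=O)=O
Why: Lemieux–Johnson oxidation (catalytic dihydroxylation, periodate cleavage of the diol) turns the allyl group into the CH2–CHO arm (future D1 and D6) without attacking the electron-rich arene.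

### Ring D (steps 16–20)

Step 16
Reactants: 32 (3R)-3-(ArA)-4-methylpentanal; 33 methyl 2,4-dimethyl-3-oxopentanoate
Product: 36 6-[(2R)-2-(ArA)-3-methylbutyl]-4-hydroxy-3,5,5-trimethyl-5,6-dihydro-2H-pyran-2-one, via dianion 34 (not isolated), via hydroxy keto ester 35 (not isolated)
Conditions: 33, LiN(i-Pr)2 (2 equiv), THF, 0 °C; then 32, −78 °C; AcOH; then camphorsulfonic acid (cat.), toluene, 60 °C
Reagents that add atoms: none
Why: The γ-carbon of the β-keto ester dianion adds to the aldehyde (γ-selective dianion aldol, creating the quaternary carbon D5) and acid then closes the δ-hydroxy ester to the six-membered β-keto lactone; the new carbinol centre forms as a mixture that is erased in step 19.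

Step 17
Reactants: 36 6-[(2R)-2-(ArA)-3-methylbutyl]-4-hydroxy-3,5,5-trimethyl-5,6-dihydro-2H-pyran-2-one
Product: 37 6-[(2R)-2-(ArA)-3-methylbutyl]-4-methoxy-3,5,5-trimethyl-5,6-dihydro-2H-pyran-2-one
Conditions: Me2SO4, K2CO3, acetone, reflux
Reagents that add atoms: dimethyl sulfate, COS(=O)(=O)OC
Why: O-methylation of the cyclic vinylogous acid (the standard 4-methoxy-5,6-dihydropyran-2-one synthesis) should put the methyl group on the D4 oxygen, the only enol oxygen present; the lactone ring holds D2 and D5 cis across D3=D4, which the later ring closure needs.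

Step 18
Reactants: 37 6-[(2R)-2-(ArA)-3-methylbutyl]-4-methoxy-3,5,5-trimethyl-5,6-dihydro-2H-pyran-2-one
Product: 38 (2E,7R)-7-(ArA)-5-hydroxy-N,3-dimethoxy-N,2,4,4,8-pentamethylnon-2-enamide
Conditions: MeNHOMe·HCl, Me3Al, CH2Cl2, 0 °C → rt; aq. HCl/Rochelle salt
Reagents that add atoms: N,O-dimethylhydroxylamine hydrochloride, CNOC.Cl
Why: Aluminium amide aminolysis of the lactone (Weinreb amide formation) opens the ring at the acyl–oxygen bond, keeps the enol ether geometry and leaves an acyl group that does not readily relactonise yet can still acylate carbon.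

Step 19
Reactants: 38 (2E,7R)-7-(ArA)-5-hydroxy-N,3-dimethoxy-N,2,4,4,8-pentamethylnon-2-enamide
Product: 39 (2E,7R)-7-(ArA)-N,3-dimethoxy-N,2,4,4,8-pentamethyl-5-oxonon-2-enamide
Conditions: Dess–Martin periodinane, CH2Cl2, rt
Reagents that add atoms: none
Why: Dess–Martin oxidation of the hindered secondary alcohol gives the D6 ketone under neutral conditions that leave the enol ether, the aryl silyl ether and the benzyl ethers alone.

Step 20
Reactants: 39 (2E,7R)-7-(ArA)-N,3-dimethoxy-N,2,4,4,8-pentamethyl-5-oxonon-2-enamide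
Product: 40 2-[(1R)-1-(ArA)-2-methylpropyl]-3-hydroxy-5-methoxy-4,4,6-trimethylcyclohexa-2,5-dien-1-one
Conditions: LiN(SiMe3)2 (3.5 equiv), THF, −78 → 0 °C; 1 M HCl
Reagents that add atoms: none
Why: The enolate at D1, the only enolisable position next to the D6 ketone, attacks the Weinreb amide carbonyl (intramolecular Claisen-type acylation, six-membered ring, D1–D2 bond) and collapse on work-up should give the enolised 1,3-diketone of ring D with the methoxy group fixed on D4; the excess base covers the acetyl group.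

### Ring C, C2 and deprotection (steps 21–24)

Step 21
Reactants: 40 2-[(1R)-1-(ArA)-2-methylpropyl]-3-hydroxy-5-methoxy-4,4,6-trimethylcyclohexa-2,5-dien-1-one
Product: 41 2-[(1R)-1-(3-acetyl-4,6-bis(benzyloxy)-2-hydroxy-5-methylphenyl)-2-methylpropyl]-3-hydroxy-5-methoxy-4,4,6-trimethylcyclohexa-2,5-dien-1-one
Conditions: Bu4NF, THF, 0 °C; NH4Cl
Reagents that add atoms: none
Why: Fluoride cleaves the aryl silyl ether selectively and releases the C8a phenol alone, both benzyl ethers being inert.

Step 22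
Reactants: 41 2-[(1R)-1-(3-acetyl-4,6-bis(benzyloxy)-2-hydroxy-5-methylphenyl)-2-methylpropyl]-3-hydroxy-5-methoxy-4,4,6-trimethylcyclohexa-2,5-dien-1-one
Product: 43 5,7-bis(benzyloxy)-8-[(1R)-1-(RD)-2-methylpropyl]-6-methyl-4H-chromen-4-one, via hemiacetal 42 (not isolated)
Conditions: NaH, HCO2Et, THF, 0 °C → rt; 1 M HCl; then TsOH·H2O (cat.), CH2Cl2, rt
Reagents that add atoms: ethyl formate, CCOC=O
Why: Claisen formylation of the acetyl methyl group and acid-catalysed cyclodehydration of the hemiacetal (the classical chromone synthesis) closes ring C on the C8a oxygen, the only free phenol, while ring D is protected as its enolate during the basic stage.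

Step 23
Reactants: 43 5,7-bis(benzyloxy)-8-[(1R)-1-(RD)-2-methylpropyl]-6-methyl-4H-chromen-4-one; 44 phenylboronic acid
Product: 45 (2S)-5,7-bis(benzyloxy)-8-[(1R)-1-(RD)-2-methylpropyl]-6-methyl-2-phenyl-2,3-dihydro-4H-chromen-4-one
Conditions: Pd(OCOCF3)2 (10 mol%), (R)-4-tert-butyl-2-(pyridin-2-yl)-4,5-dihydrooxazole (12 mol%), NH4PF6 (30 mol%), H2O (5 equiv), ClCH2CH2Cl, 60 °C
Reagents that add atoms: none
Why: Palladium-catalysed asymmetric conjugate addition of an arylboronic acid to a chromone forms the C2–phenyl bond irreversibly under weakly acidic conditions, so C2 is set by the chiral ligand (enantiomer chosen for 2S) independently of the remote C1' centre and cannot equilibrate by ring opening.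

Step 24
Reactants: 45 (2S)-5,7-bis(benzyloxy)-8-[(1R)-1-(RD)-2-methylpropyl]-6-methyl-2-phenyl-2,3-dihydro-4H-chromen-4-one
Product: 46 (2S)-5,7-dihydroxy-8-[(1R)-1-(RD)-2-methylpropyl]-6-methyl-2-phenyl-2,3-dihydro-4H-chromen-4-one
Conditions: H2 (1 atm), 10% Pd on carbon, EtOAc, rt; no acid in the work-up
Reagents that add atoms: none
Why: Hydrogenolysis of the two aryl benzyl ethers should spare the flavanone C2–O bond, the C4 ketone and the tetrasubstituted push-pull alkenes of ring D, giving the target.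

## Compound list

1 | (4R)-4-benzyl-1,3-oxazolidin-2-one | O=C1N[C@H](Cc2ccccc2)CO1 | starting material
2 | 3-methylbutanoyl chloride | CC(C)CC(Cl)=O | starting material
3 | (4R)-4-benzyl-3-(3-methylbutanoyl)-1,3-oxazolidin-2-one | CC(C)CC(=O)N1[C@H](Cc2ccccc2)COC1=O | intermediate
4 | 3-bromoprop-1-ene (allyl bromide) | C=CCBr | starting material
5 | sodium (1Z)-1-[(4R)-4-benzyl-2-oxo-1,3-oxazolidin-3-yl]-3-methylbut-1-en-1-olate | CC(C)/C=C(\[O-])N1[C@H](Cc2ccccc2)COC1=O.[Na+] | intermediate
6 | (4R)-4-benzyl-3-[(2R)-2-(propan-2-yl)pent-4-enoyl]-1,3-oxazolidin-2-one | C=CC[C@@H](C(=O)N1[C@H](Cc2ccccc2)COC1=O)C(C)C | intermediate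
7 | (2R)-2-(propan-2-yl)pent-4-eneperoxoic acid | C=CC[C@@H](C(=O)OO)C(C)C | intermediate
8 | (2R)-2-(propan-2-yl)pent-4-enoic acid | C=CC[C@@H](C(O)=O)C(C)C | intermediate
9 | ethyl (2R)-2-(propan-2-yl)pent-4-enoate | C=CC[C@@H](C(=O)OCC)C(C)C | intermediate
10 | lithium (3R)-1,1-dibromo-3-(propan-2-yl)hexa-1,5-dien-2-olate | C=CC[C@@H](C([O-])=C(Br)Br)C(C)C.[Li+] | intermediate
11 | lithium (3R)-3-(propan-2-yl)hex-5-en-1-yn-1-olate | C=CC[C@@H](C#C[O-])C(C)C.[Li+] | intermediate
12 | tri(propan-2-yl){[(3R)-3-(propan-2-yl)hex-5-en-1-yn-1-yl]oxy}silane | C=CC[C@@H](C#CO[Si](C(C)C)(C(C)C)C(C)C)C(C)C | intermediate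
13 | ethyl 2-(benzyloxy)acetate | CCOC(=O)COCc1ccccc1 | starting material
14 | acetaldehyde | CC=O | starting material
15 | ethyl 2-(benzyloxy)-3-hydroxybutanoate (diastereomer mixture) | CCOC(=O)C(OCc1ccccc1)C(C)O | intermediate
16 | ethyl 2-(benzyloxy)-3-[(methylsulfonyl)oxy]butanoate | CCOC(=O)C(OCc1ccccc1)C(C)OS(C)(=O)=O | intermediate
17 | ethyl (2Z)-2-(benzyloxy)but-2-enoate | CCOC(=O)/C(OCc1ccccc1)=C/C | intermediate
18 | (2Z)-2-(benzyloxy)-N-methoxy-N-methylbut-2-enamide | CON(C)C(=O)/C(OCc1ccccc1)=C/C | intermediate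
19 | (3Z)-3-(benzyloxy)pent-3-en-2-one | CC(=O)/C(OCc1ccccc1)=C/C | intermediate
20 | (5Z)-5-(benzyloxy)-1,1,1-trifluorohept-5-ene-2,4-dione | O=C(CC(=O)C(F)(F)F)/C(OCc1ccccc1)=C/C | intermediate
21 | (3Z)-3-(benzyloxy)-1-diazopent-3-en-2-one | C/C=C(\OCc1ccccc1)C(=O)C=[N+]=[N-] | intermediate
22 | (3Z)-3-(benzyloxy)penta-1,3-dien-1-one | C/C=C(\OCc1ccccc1)C=C=O | intermediate
23 | 4-[(1Z)-1-(benzyloxy)prop-1-en-1-yl]-2-[(3R)-2-methylhex-5-en-3-yl]-3-[(triisopropylsilyl)oxy]cyclobut-2-en-1-one (C4 epimers) | C=CC[C@@H](C1=C(O[Si](C(C)C)(C(C)C)C(C)C)C(/C(OCc2ccccc2)=C/C)C1=O)C(C)C | intermediate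
24 | (3E,5Z)-5-(benzyloxy)-2-[(3R)-2-methylhex-5-en-3-yl]-3-[(triisopropylsilyl)oxy]hepta-1,3,5-trien-1-one | C=CC[C@@H](C(=C=O)/C(O[Si](C(C)C)(C(C)C)C(C)C)=C\C(OCc1ccccc1)=C\C)C(C)C | intermediate
25 | 5-(benzyloxy)-6-methyl-2-[(3R)-2-methylhex-5-en-3-yl]-3-[(triisopropylsilyl)oxy]cyclohexa-2,4-dien-1-one (C6 epimers) | C=CC[C@@H](C1=C(O[Si](C(C)C)(C(C)C)C(C)C)C=C(OCc2ccccc2)C(C)C1=O)C(C)C | intermediate
26 | 5-(benzyloxy)-6-methyl-2-[(3R)-2-methylhex-5-en-3-yl]-3-[(triisopropylsilyl)oxy]phenol | C=CC[C@@H](c1c(O)c(C)c(OCc2ccccc2)cc1O[Si](C(C)C)(C(C)C)C(C)C)C(C)C | intermediate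
27 | {3,5-bis(benzyloxy)-4-methyl-2-[(3R)-2-methylhex-5-en-3-yl]phenoxy}triisopropylsilane | C=CC[C@@H](c1c(OCc2ccccc2)c(C)c(OCc2ccccc2)cc1O[Si](C(C)C)(C(C)C)C(C)C)C(C)C | intermediate
28 | {3,5-bis(benzyloxy)-2-bromo-4-methyl-6-[(3R)-2-methylhex-5-en-3-yl]phenoxy}triisopropylsilane | C=CC[C@@H](c1c(OCc2ccccc2)c(C)c(OCc2ccccc2)c(Br)c1O[Si](C(C)C)(C(C)C)C(C)C)C(C)C | intermediate
29 | {2,4-bis(benzyloxy)-3-methyl-5-[(3R)-2-methylhex-5-en-3-yl]-6-[(triisopropylsilyl)oxy]phenyl}lithium | C=CC[C@@H](c1c(OCc2ccccc2)c(C)c(OCc2ccccc2)c([Li])c1O[Si](C(C)C)(C(C)C)C(C)C)C(C)C | intermediate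
30 | 1-{2,4-bis(benzyloxy)-3-methyl-5-[(3R)-2-methylhex-5-en-3-yl]-6-[(triisopropylsilyl)oxy]phenyl}ethan-1-one | C=CC[C@@H](c1c(OCc2ccccc2)c(C)c(OCc2ccccc2)c(C(C)=O)c1O[Si](C(C)C)(C(C)C)C(C)C)C(C)C | intermediate
31 | (4R)-4-(ArA)-5-methylhexane-1,2-diol (C2 epimers) | OCC(O)C[C@@H](c1c(OCc2ccccc2)c(C)c(OCc2ccccc2)c(C(C)=O)c1O[Si](C(C)C)(C(C)C)C(C)C)C(C)C | intermediate
32 | (3R)-3-(ArA)-4-methylpentanal | O=CC[C@@H](c1c(OCc2ccccc2)c(C)c(OCc2ccccc2)c(C(C)=O)c1O[Si](C(C)C)(C(C)C)C(C)C)C(C)C | intermediate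
33 | methyl 2,4-dimethyl-3-oxopentanoate | COC(=O)C(C)C(=O)C(C)C | starting material
34 | dilithium 1-methoxy-2,4-dimethylpenta-1,3-diene-1,3-diolate (dianion of 33) | [Li+].[Li+].COC([O-])=C(C)C([O-])=C(C)C | intermediate
35 | methyl (7R)-7-(ArA)-5-hydroxy-2,4,4,8-tetramethyl-3-oxononanoate (epimers at C2 and C5) | COC(=O)C(C)C(=O)C(C)(C)C(O)C[C@@H](c1c(OCc2ccccc2)c(C)c(OCc2ccccc2)c(C(C)=O)c1O[Si](C(C)C)(C(C)C)C(C)C)C(C)C | intermediate
36 | 6-[(2R)-2-(ArA)-3-methylbutyl]-4-hydroxy-3,5,5-trimethyl-5,6-dihydro-2H-pyran-2-one (C6 epimers, enol form) | O=C1OC(C[C@@H](c2c(OCc3ccccc3)c(C)c(OCc3ccccc3)c(C(C)=O)c2O[Si](C(C)C)(C(C)C)C(C)C)C(C)C)C(C)(C)C(O)=C1C | intermediate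
37 | 6-[(2R)-2-(ArA)-3-methylbutyl]-4-methoxy-3,5,5-trimethyl-5,6-dihydro-2H-pyran-2-one (C6 epimers) | COC1=C(C)C(=O)OC(C[C@@H](c2c(OCc3ccccc3)c(C)c(OCc3ccccc3)c(C(C)=O)c2O[Si](C(C)C)(C(C)C)C(C)C)C(C)C)C1(C)C | intermediate
38 | (2E,7R)-7-(ArA)-5-hydroxy-N,3-dimethoxy-N,2,4,4,8-pentamethylnon-2-enamide (C5 epimers) | CON(C)C(=O)/C(C)=C(/OC)C(C)(C)C(O)C[C@@H](c1c(OCc2ccccc2)c(C)c(OCc2ccccc2)c(C(C)=O)c1O[Si](C(C)C)(C(C)C)C(C)C)C(C)C | intermediate
39 | (2E,7R)-7-(ArA)-N,3-dimethoxy-N,2,4,4,8-pentamethyl-5-oxonon-2-enamide | CON(C)C(=O)/C(C)=C(/OC)C(C)(C)C(=O)C[C@@H](c1c(OCc2ccccc2)c(C)c(OCc2ccccc2)c(C(C)=O)c1O[Si](C(C)C)(C(C)C)C(C)C)C(C)C | intermediate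
40 | 2-[(1R)-1-(ArA)-2-methylpropyl]-3-hydroxy-5-methoxy-4,4,6-trimethylcyclohexa-2,5-dien-1-one | COC1=C(C)C(=O)C([C@@H](c2c(OCc3ccccc3)c(C)c(OCc3ccccc3)c(C(C)=O)c2O[Si](C(C)C)(C(C)C)C(C)C)C(C)C)=C(O)C1(C)C | intermediate
41 | 2-[(1R)-1-(3-acetyl-4,6-bis(benzyloxy)-2-hydroxy-5-methylphenyl)-2-methylpropyl]-3-hydroxy-5-methoxy-4,4,6-trimethylcyclohexa-2,5-dien-1-one | COC1=C(C)C(=O)C([C@@H](c2c(OCc3ccccc3)c(C)c(OCc3ccccc3)c(C(C)=O)c2O)C(C)C)=C(O)C1(C)C | intermediate
42 | 5,7-bis(benzyloxy)-2-hydroxy-8-[(1R)-1-(RD)-2-methylpropyl]-6-methyl-2,3-dihydro-4H-chromen-4-one (C2 epimers) | COC1=C(C)C(=O)C([C@@H](c2c(OCc3ccccc3)c(C)c(OCc3ccccc3)c3c2OC(O)CC3=O)C(C)C)=C(O)C1(C)C | intermediate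
43 | 5,7-bis(benzyloxy)-8-[(1R)-1-(RD)-2-methylpropyl]-6-methyl-4H-chromen-4-one | COC1=C(C)C(=O)C([C@@H](c2c(OCc3ccccc3)c(C)c(OCc3ccccc3)c3c2OC=CC3=O)C(C)C)=C(O)C1(C)C | intermediate
44 | phenylboronic acid | OB(O)c1ccccc1 | starting material
45 | (2S)-5,7-bis(benzyloxy)-8-[(1R)-1-(RD)-2-methylpropyl]-6-methyl-2-phenyl-2,3-dihydro-4H-chromen-4-one | COC1=C(C)C(=O)C([C@@H](c2c(OCc3ccccc3)c(C)c(OCc3ccccc3)c3c2O[C@H](c2ccccc2)CC3=O)C(C)C)=C(O)C1(C)C | intermediate
46 | (2S)-5,7-dihydroxy-8-[(1R)-1-(RD)-2-methylpropyl]-6-methyl-2-phenyl-2,3-dihydro-4H-chromen-4-one | COC1=C(C)C(=O)C([C@@H](c2c(O)c(C)c(O)c3c2O[C@H](c2ccccc2)CC3=O)C(C)C)=C(O)C1(C)C | target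

## Step count

Total: 24 steps. Longest linear sequence: 19 steps (steps 1–5, then 11–24); the diazo ketone branch (steps 6–10) is of equal length to the alkyne branch.

## Steps most likely to fail

**Step 11 (benzannulation).** Capture of the photogenerated vinylketene by the α-branched siloxyalkyne may be slow. Ketene dimerisation, secondary photoreactions of the benzyl enol ether and acylation of the product phenol by remaining ketene would then lower the conversion. The fallback sets out from siloxyalkyne 12 and returns at phenol 26; it generates the same vinylketene thermally, without light. Benzyl alcohol and trichloroethene (KH) give benzyl (E)-1,2-dichloroethenyl ether F1. n-BuLi (2 equiv) followed by a proton quench converts it into (ethynyloxy)methylbenzene F2. Its [2+2] cycloaddition with methylketene F3 (formed in the flask from propanoyl chloride and Et3N) gives 3-(benzyloxy)-4-methylcyclobut-2-en-1-one F4. Heating F4 with 12 in toluene at 80–110 °C opens the cyclobutenone to vinylketene 22, and the cascade through 23, 24 and 25 continues to 26 (the thermal cyclobutenone form of the Danheiser benzannulation).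

**Step 20 (closure of ring D).** The ring closure may stall: the attacking carbon D1 carries the bulky C1' substituent, and the amide carbonyl is hindered and deactivated by the β-methoxy group, so O-acylation of the enolate or simple recovery of the amide could dominate. The fallback sets out from aldehyde 32 and returns at 40; it closes the ring first and methylates afterwards. Methyl 2-methylpropanoate is acylated with propanoyl chloride (LiN(i-Pr)2) to give methyl 2,2-dimethyl-3-oxopentanoate F5. Its lithium enolate, which can form only on the ethyl side, adds to 32 to give methyl (7R)-7-(ArA)-5-hydroxy-2,2,4,8-tetramethyl-3-oxononanoate F6. Dess–Martin oxidation gives methyl (7R)-7-(ArA)-2,2,4,8-tetramethyl-3,5-dioxononanoate F7. Its dianion (LiN(SiMe3)2) closes the ring by Dieckmann condensation of D1 onto the ester, giving 2-[(1R)-1-(ArA)-2-methylpropyl]-3,5-dihydroxy-4,4,6-trimethylcyclohexa-2,5-dien-1-one F8. O-methylation with Me3SiCHN2 is then expected at the enol oxygen flanked by the ring methyl carbon and the gem-dimethyl carbon, since the other two oxygens sit next to the bulky C1' substituent. This gives 40 after separation from any regioisomeric enol ether.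

**Step 23 (C2 stereocentre).** The enolised ring D may bind palladium and slow the catalyst, or the electron-rich 5,7-dioxygenated chromone may insert slowly and with poor facial selectivity. The fallback sets out from phenol 41 and returns at 45; it forms the C2–O bond last instead of the C2–aryl bond. Claisen–Schmidt condensation of the acetyl group with benzaldehyde (KOH, EtOH) gives 2-[(1R)-1-{4,6-bis(benzyloxy)-2-hydroxy-5-methyl-3-[(2E)-3-phenylprop-2-enoyl]phenyl}-2-methylpropyl]-3-hydroxy-5-methoxy-4,4,6-trimethylcyclohexa-2,5-dien-1-one F9. This chalcone is closed by intramolecular oxa-Michael addition with a cinchona-alkaloid thiourea catalyst. If selectivity is poor, it is closed with NaOAc in EtOH and the two C2 epimers, which are diastereomers because of C1', are separated by chromatography to give 45.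

## Further compounds

F1 | step 11 | benzyl (E)-1,2-dichloroethenyl ether | Cl/C=C(/Cl)OCc1ccccc1
F2 | step 11 | (ethynyloxy)methylbenzene | C#COCc1ccccc1
F3 | step 11 | methylketene (prop-1-en-1-one) | CC=C=O
F4 | step 11 | 3-(benzyloxy)-4-methylcyclobut-2-en-1-one | CC1C(=O)C=C1OCc1ccccc1
F5 | step 20 | methyl 2,2-dimethyl-3-oxopentanoate | CCC(=O)C(C)(C)C(=O)OC
F6 | step 20 | methyl (7R)-7-(ArA)-5-hydroxy-2,2,4,8-tetramethyl-3-oxononanoate | COC(=O)C(C)(C)C(=O)C(C)C(O)C[C@@H](c1c(OCc2ccccc2)c(C)c(OCc2ccccc2)c(C(C)=O)c1O[Si](C(C)C)(C(C)C)C(C)C)C(C)C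
F7 | step 20 | methyl (7R)-7-(ArA)-2,2,4,8-tetramethyl-3,5-dioxononanoate | COC(=O)C(C)(C)C(=O)C(C)C(=O)C[C@@H](c1c(OCc2ccccc2)c(C)c(OCc2ccccc2)c(C(C)=O)c1O[Si](C(C)C)(C(C)C)C(C)C)C(C)C
F8 | step 20 | 2-[(1R)-1-(ArA)-2-methylpropyl]-3,5-dihydroxy-4,4,6-trimethylcyclohexa-2,5-dien-1-one | CC1=C(O)C(C)(C)C(O)=C([C@@H](c2c(OCc3ccccc3)c(C)c(OCc3ccccc3)c(C(C)=O)c2O[Si](C(C)C)(C(C)C)C(C)C)C(C)C)C1=O
F9 | step 23 | 2-[(1R)-1-{4,6-bis(benzyloxy)-2-hydroxy-5-methyl-3-[(2E)-3-phenylprop-2-enoyl]phenyl}-2-methylpropyl]-3-hydroxy-5-methoxy-4,4,6-trimethylcyclohexa-2,5-dien-1-one | COC1=C(C)C(=O)C([C@@H](c2c(OCc3ccccc3)c(C)c(OCc3ccccc3)c(C(=O)/C=C/c3ccccc3)c2O)C(C)C)=C(O)C1(C)C
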